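Molar per hour was the unit I reached for first. Thursday's flask lost solid substrate at 0.298 M h⁻¹ over its first 3.00 h, and Friday's smaller charge lost it at 0.301 M h⁻¹ over 120 min. The pace did not follow the charge, so I read this as zero-order dissolving into starting material, a straight line in time. At that pace 1.5 M lasts 5.03 h; I call this the clearance time, the charge divided by the dissolving rate. Thursday's reading at 8.00 h stands at 0 %.

| flask | solid substrate | temperature | remark | time |
|---|---|---|---|---|
| Thursday's | 1.5 M | 100 °C | the very flask that is asked about, followed so far |  |
| Friday's | 1 M | 100 °C | run made earlier |  |
| flask | 1.5 M | 100 °C |  | 25 h |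

Thursday's run (percent of the solid substrate charged)

| time / h | target / % | solid substrate / % |
|---|---|---|
| 3.00 | 27.7 | 40.3 |
| 8.00 | 56.2 | 0 |
| 15.0 | 43.8 | 0.1 |
| 25.0 | 38.2 | 0 |

Friday's run (percent of the solid substrate charged)

| time / min | target / % | solid substrate / % |
|---|---|---|
| 8.00 | 0 | 95.0 |
| 20.0 | 2.4 | 89.3 |
| 50.0 | 8.4 | 72.3 |
| 120 | 26.7 | 39.8 |

(scatter of a reading: 1 percentage point)

- as a solid, counted per litre of solution: solid substrate
- target taken out counts as made
- what was read earlier has a scatter of 1 percentage point, one standard deviation
- candidate steps: starting material <-> target; starting material <-> isomer of the product; solid substrate <-> starting material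
- at the start none of the solid substrate is in solution
- the earlier runs do not show what temperature does; that part of a forecast is a guess

- blue: at 25 h raise the temperature by 20 K, then wait 8.0 h
- violet: at 25 h take out 90 % of the target then present, then wait 8.0 h
- grey: change nothing and wait 8.0 h more

* target, in percent of the solid substrate first charged, at 25 h
* which option adds most target ("none" when 2 percentage points or less is all one gets) (blue / violet / grey / none)
* target present, with what was taken out counted in, in percent of the solid substrate first charged, after blue
* target present, with what was taken out counted in, in percent of the solid substrate first charged, after violet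

The target at 25 h I took from Thursday's reading, 38.2 %. For violet I solved two extreme versions of the flask. If the cut flask stands still for the wait, the total stays at 38.2 %. If what remains at once takes target's present share, the total reaches 59.4 %. I expected the real flask between them. The flask's clearance time is shorter than the time of the cut, and Thursday's solid reading at 25.0 h stands at 0 %, so I counted on no fresh feed from the solid, and the refill had to come from what was already in solution. Thursday's target reading fell 5.6 percentage points over the last 10.0 h of the run, so I expected no gain from grey; I backed violet and left blue as a guess.

The forecast gave 38.2 % now, violet as best, 36.5 % after blue and 52 % after violet, holding that “The starting-material pool quickly refills target”.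

The flask gave 37.0 % at 25 h, and violet was best at 46.9 %, a gain of 9.8 points. That total lies below my upper version and above my lower one. Blue gave 23.5 %.

    starting material ⇌ target (K = 4.60, k = 2.80 × 10⁻⁴ s⁻¹, Ea = 110 kJ mol⁻¹, ΔH = −17.0 kJ mol⁻¹)
    starting material ⇌ isomer of the product (K = 9.40, k = 9.60 × 10⁻⁵ s⁻¹, Ea = 124 kJ mol⁻¹, ΔH = 6.00 kJ mol⁻¹)
    solid substrate ⇌ starting material, rate k3*(cs3 - [starting material]) while solid is left; crystals form when [starting material] > cs3 (solubility = 1.00 M, k = 9.90 × 10⁻⁵ s⁻¹)
    (constants at 100 °C)

At 2.50 h the clearance line leaves 50.3 % of the solid, and the flask held 50.9 %. On the 75 °C repeat I ran the same line at the same rate, which is a guess there. It ends at 5.03 h, 20.0 h before the look at 25 h, and that flask stood at 0 % solid with target at 63.0 %.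

(The readings come from a simulation on assumed constants; noise was put on by code.)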